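**Plan**

1. Retrosynthesis: the two O-benzyl groups and the C2=C3 unsaturation are removed first, giving a trans-dihydroflavonol. Ring C is then cut at O1–C2 (chalcone epoxide), then the oxirane oxygen and the Cα=Cβ bond (aldol), and last the acetyl–aryl bond and the C–O bond at the future C5 of ring A.
2. Forward: ring A is built up from 2-methoxyresorcinol (C–H borylation/oxidation, ortho-lithiation/acetylation). Ring B is joined as its aldehyde by Claisen–Schmidt condensation, the enone is epoxidised, and ring C closes last.
3. Enabling feature: C2 is benzylic to ring B and bonded to O1, and C3 carries an oxygen. The C2–C3 pair is therefore the opened form of an oxirane, which the oxygen on C8a can open at the benzylic carbon while the oxirane oxygen stays on C3.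
4. Regiochemistry: the oxygen of the future C5 stays benzylated while the oxygens of C8a and C7 are unmasked, so only the 8-methoxy (not the 6-methoxy) chromanone can form.
5. Stereochemistry: the target has no stereocentre. C2 and C3 exist only in 13–15 as a racemic trans pair, set by trans epoxidation of the E-enone and anti opening, and both are erased in step 9.

Key step: step 8

Assumption: all chiral intermediates are racemic; descriptors and SMILES show one enantiomer only to fix the relative configuration.

**Route**

Step 1
Reactants: 1 2-methoxyresorcinol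
Product: 2 2-methoxy-1,3-bis(methoxymethoxy)benzene
Conditions: NaH, MOMCl, DMF, 0 °C → rt
Reagents that add atoms: chloromethyl methyl ether, COCCl
Why: Double Williamson-type O-alkylation of the sodium bis-phenoxide by the reactive α-chloro ether should give the mirror-symmetric bis-acetal that the later desymmetrisation relies on.

Step 2
Reactants: 2 2-methoxy-1,3-bis(methoxymethoxy)benzene
Product: 4 4-methoxy-3,5-bis(methoxymethoxy)phenol, via pinacol arylboronate 3 (not isolated)
Conditions: [Ir(OMe)(cod)]2 (cat.), 4,4'-di-tert-butyl-2,2'-bipyridine (cat.), B2pin2, THF, 80 °C; then 30% aq. H2O2, aq. NaOH, 0 °C → rt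
Reagents that add atoms: bis(pinacolato)diboron, CC1(C)OB(OC1(C)C)B1OC(C)(C)C(C)(C)O1 (supplies the boryl group of 3 only); hydrogen peroxide, OO (supplies the phenol oxygen of 4)
Why: Iridium-catalysed aromatic C–H borylation is sterically governed and should touch only C5, the one C–H without an ortho substituent, and alkaline peroxide then turns C–B into C–O by aryl migration from boron to oxygen (one-pot borylation–oxidation).

Step 3
Reactants: 4 4-methoxy-3,5-bis(methoxymethoxy)phenol
Product: 5 5-(benzyloxy)-2-methoxy-1,3-bis(methoxymethoxy)benzene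
Conditions: BnBr, K2CO3, DMF, rt
Reagents that add atoms: benzyl bromide, BrCc1ccccc1
Why: Williamson ether synthesis on the only free phenol installs an acid-stable group that later distinguishes this oxygen from the two acetal-protected ones.

Step 4
Reactants: 5 5-(benzyloxy)-2-methoxy-1,3-bis(methoxymethoxy)benzene; 6 N-methoxy-N-methylacetamide
Product: 9 1-[6-(benzyloxy)-3-methoxy-2,4-bis(methoxymethoxy)phenyl]ethan-1-one, via aryllithium 7 (not isolated), via tetrahedral lithium adduct 8 (not isolated)
Conditions: n-BuLi, THF, 0 °C; then 6, −78 °C → rt; aq. NH4Cl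
Reagents that add atoms: n-butyllithium, [Li]CCCC (supplies the lithium of 7 and 8 only)
Why: Directed ortho-metalation should occur at one of the two symmetry-equivalent ring C–H bonds, each flanked by the coordinating OMOM group and the benzyloxy group, and acylation by the N-methoxy-N-methylamide stops at the ketone because the chelated adduct 8 collapses only on work-up (Weinreb ketone synthesis).

Step 5
Reactants: 10 3-hydroxy-4,5-dimethoxybenzaldehyde
Product: 11 3-(benzyloxy)-4,5-dimethoxybenzaldehyde
Conditions: BnBr, K2CO3, DMF, rt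
Reagents that add atoms: benzyl bromide, BrCc1ccccc1
Why: Williamson ether synthesis on the single phenol of a non-enolisable aldehyde that is stable to carbonate base.

Step 6
Reactants: 9 1-[6-(benzyloxy)-3-methoxy-2,4-bis(methoxymethoxy)phenyl]ethan-1-one; 11 3-(benzyloxy)-4,5-dimethoxybenzaldehyde
Product: 12 (E)-1-[6-(benzyloxy)-3-methoxy-2,4-bis(methoxymethoxy)phenyl]-3-[3-(benzyloxy)-4,5-dimethoxyphenyl]prop-2-en-1-one
Conditions: KOH, EtOH, rt
Reagents that add atoms: none
Why: Claisen–Schmidt condensation (aldol addition of the methyl ketone enolate to the non-enolisable aldehyde, then E1cB dehydration) should give the thermodynamically preferred E-enone, and with every phenol masked no flavanone can form.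

Step 7
Reactants: 12 (E)-1-[6-(benzyloxy)-3-methoxy-2,4-bis(methoxymethoxy)phenyl]-3-[3-(benzyloxy)-4,5-dimethoxyphenyl]prop-2-en-1-one
Product: 13 rac-[6-(benzyloxy)-3-methoxy-2,4-bis(methoxymethoxy)phenyl]{(2S,3R)-3-[3-(benzyloxy)-4,5-dimethoxyphenyl]oxiran-2-yl}methanone (trans epoxide)
Conditions: 30% aq. H2O2, aq. NaOH, MeOH–THF, 0 °C → rt
Reagents that add atoms: hydrogen peroxide, OO
Why: Weitz–Scheffer nucleophilic epoxidation (conjugate addition of hydroperoxide anion, then closure of the enolate onto the O–O bond) should give the racemic trans oxirane from the E-enone, the relative configuration following from the enone geometry and the preference of the stepwise closure for the trans product, while the masked ortho oxygens rule out aurone formation.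

Step 8
Reactants: 13 rac-[6-(benzyloxy)-3-methoxy-2,4-bis(methoxymethoxy)phenyl]{(2S,3R)-3-[3-(benzyloxy)-4,5-dimethoxyphenyl]oxiran-2-yl}methanone
Product: 15 rac-(2S,3S)-5-(benzyloxy)-2-[3-(benzyloxy)-4,5-dimethoxyphenyl]-3,7-dihydroxy-8-methoxy-2,3-dihydro-4H-chromen-4-one (trans), via diphenol epoxide 14 (not isolated)
Conditions: conc. HCl, MeOH–THF, 50 °C
Reagents that add atoms: none
Why: Methanolic HCl solvolyses both MOM acetals (released as dimethoxymethane) to diphenol 14, whose carbonyl-flanking phenol oxygen (future O1 on C8a) attacks the protonated oxirane at the benzylic carbon anti to the departing oxirane oxygen, which remains on the future C3 as the hydroxyl. The closest known reaction type is the acid-promoted deprotection–cyclisation of 2'-O-methoxymethyl chalcone epoxides to trans-dihydroflavonols, the stepwise form of the Algar–Flynn–Oyamada reaction. Ring C closes in a 6-endo-tet mode (O1–C2), the breaking oxirane C–O bond lying inside the new ring. The new stereocentre C2 is controlled by the existing oxirane centre that becomes C3: inversion at the benzylic carbon with retention at C3 turns the trans epoxide into the trans 2,3-relationship, and any cis isomer from a more cationic opening is harmless because step 9 removes both centres. The step needs 6-endo over 5-exo opening and closure by the correct oxygen: the first is secured because ring B stabilises positive charge at the benzylic carbon while the carbon next to the ketone is deactivated, the second because the benzyl ether on the other ortho oxygen (future C5–O) survives conditions that cleave only the acetals and the para phenol (future 7-OH) cannot reach.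

Step 9
Reactants: 15 rac-(2S,3S)-5-(benzyloxy)-2-[3-(benzyloxy)-4,5-dimethoxyphenyl]-3,7-dihydroxy-8-methoxy-2,3-dihydro-4H-chromen-4-one
Product: 16 5-(benzyloxy)-2-[3-(benzyloxy)-4,5-dimethoxyphenyl]-3,7-dihydroxy-8-methoxy-4H-chromen-4-one
Conditions: I2, KOAc, AcOH, 100 °C
Reagents that add atoms: none
Why: Iodine-mediated dehydrogenation of a flavanonol (acetate-assisted enolisation towards C3, iodination, loss of HI to the 3,4-dione tautomer, then tautomerisation) should give the aromatic 3-hydroxy-4-pyranone and remove both stereocentres.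

Step 10
Reactants: 16 5-(benzyloxy)-2-[3-(benzyloxy)-4,5-dimethoxyphenyl]-3,7-dihydroxy-8-methoxy-4H-chromen-4-one
Product: 17 3,5,7-trihydroxy-2-(3-hydroxy-4,5-dimethoxyphenyl)-8-methoxy-4H-chromen-4-one (CNP0225742.0)
Conditions: H2 (1 atm), 10% Pd/C, EtOAc–MeOH, rt
Reagents that add atoms: none
Why: Catalytic hydrogenolysis should cleave both aryl benzyl ethers, while the C2=C3 bond, being part of the aromatic 4-pyranone, is not reduced under these mild conditions.

**Compound list**

1 | 2-methoxyresorcinol | COc1c(O)cccc1O | starting material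
2 | 2-methoxy-1,3-bis(methoxymethoxy)benzene | COCOc1cccc(OCOC)c1OC | intermediate
3 | 2-[4-methoxy-3,5-bis(methoxymethoxy)phenyl]-4,4,5,5-tetramethyl-1,3,2-dioxaborolane | COCOc1cc(B2OC(C)(C)C(C)(C)O2)cc(OCOC)c1OC | intermediate (not isolated)
4 | 4-methoxy-3,5-bis(methoxymethoxy)phenol | COCOc1cc(O)cc(OCOC)c1OC | intermediate
5 | 5-(benzyloxy)-2-methoxy-1,3-bis(methoxymethoxy)benzene | COCOc1cc(OCc2ccccc2)cc(OCOC)c1OC | intermediate
6 | N-methoxy-N-methylacetamide | CC(=O)N(C)OC | starting material
7 | [6-(benzyloxy)-3-methoxy-2,4-bis(methoxymethoxy)phenyl]lithium | [Li]c1c(OCOC)c(OC)c(OCOC)cc1OCc1ccccc1 | intermediate (not isolated)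
8 | lithium 1-[6-(benzyloxy)-3-methoxy-2,4-bis(methoxymethoxy)phenyl]-1-[methoxy(methyl)amino]ethan-1-olate (racemic) | [Li]OC(C)(N(C)OC)c1c(OCOC)c(OC)c(OCOC)cc1OCc1ccccc1 | intermediate (not isolated)
9 | 1-[6-(benzyloxy)-3-methoxy-2,4-bis(methoxymethoxy)phenyl]ethan-1-one | CC(=O)c1c(OCOC)c(OC)c(OCOC)cc1OCc1ccccc1 | intermediate
10 | 3-hydroxy-4,5-dimethoxybenzaldehyde | COc1cc(C=O)cc(O)c1OC | starting material
11 | 3-(benzyloxy)-4,5-dimethoxybenzaldehyde | COc1cc(C=O)cc(OCc2ccccc2)c1OC | intermediate
12 | (E)-1-[6-(benzyloxy)-3-methoxy-2,4-bis(methoxymethoxy)phenyl]-3-[3-(benzyloxy)-4,5-dimethoxyphenyl]prop-2-en-1-one | COCOc1cc(OCc2ccccc2)c(C(=O)/C=C/c2cc(OC)c(OC)c(OCc3ccccc3)c2)c(OCOC)c1OC | intermediate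
13 | rac-[6-(benzyloxy)-3-methoxy-2,4-bis(methoxymethoxy)phenyl]{(2S,3R)-3-[3-(benzyloxy)-4,5-dimethoxyphenyl]oxiran-2-yl}methanone | COCOc1cc(OCc2ccccc2)c(C(=O)[C@H]2O[C@@H]2c2cc(OC)c(OC)c(OCc3ccccc3)c2)c(OCOC)c1OC | intermediate
14 | rac-[6-(benzyloxy)-2,4-dihydroxy-3-methoxyphenyl]{(2S,3R)-3-[3-(benzyloxy)-4,5-dimethoxyphenyl]oxiran-2-yl}methanone | COc1c(O)cc(OCc2ccccc2)c(C(=O)[C@H]2O[C@@H]2c2cc(OC)c(OC)c(OCc3ccccc3)c2)c1O | intermediate (not isolated)
15 | rac-(2S,3S)-5-(benzyloxy)-2-[3-(benzyloxy)-4,5-dimethoxyphenyl]-3,7-dihydroxy-8-methoxy-2,3-dihydro-4H-chromen-4-one | O=C1c2c(OCc3ccccc3)cc(O)c(OC)c2O[C@@H](c2cc(OC)c(OC)c(OCc3ccccc3)c2)[C@@H]1O | intermediate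
16 | 5-(benzyloxy)-2-[3-(benzyloxy)-4,5-dimethoxyphenyl]-3,7-dihydroxy-8-methoxy-4H-chromen-4-one | O=c1c(O)c(-c2cc(OC)c(OC)c(OCc3ccccc3)c2)oc2c(OC)c(O)cc(OCc3ccccc3)c12 | intermediate
17 | 3,5,7-trihydroxy-2-(3-hydroxy-4,5-dimethoxyphenyl)-8-methoxy-4H-chromen-4-one | COc1cc(-c2oc3c(OC)c(O)cc(O)c3c(=O)c2O)cc(O)c1OC | target

**Totals**

Total step count: 10. Longest linear sequence: 9 steps (steps 1, 2, 3, 4, 6, 7, 8, 9, 10 from 2-methoxyresorcinol); step 5 is a one-step side branch.

**Steps most likely to fail**

1. Step 8. After acetal cleavage the protonated oxirane may be captured at the benzylic carbon by methanol or chloride faster than by the phenol, aryl migration or 5-exo closure may compete, and prolonged acid may begin to cleave the benzyl ether peri to the carbonyl. The fallback separates unmasking from C–O bond formation and forms O1–C2 under neutral conditions. It sets out from chalcone 12. OsO4-catalysed syn-dihydroxylation with N-methylmorpholine N-oxide in acetone–water should give rac-(2S,3R)-1-[6-(benzyloxy)-3-methoxy-2,4-bis(methoxymethoxy)phenyl]-3-[3-(benzyloxy)-4,5-dimethoxyphenyl]-2,3-dihydroxypropan-1-one F1, which has the same relative configuration as the trans epoxide. Mild methanolic HCl then removes both MOM groups to give rac-(2S,3R)-1-[6-(benzyloxy)-2,4-dihydroxy-3-methoxyphenyl]-3-[3-(benzyloxy)-4,5-dimethoxyphenyl]-2,3-dihydroxypropan-1-one F2. Intramolecular Mitsunobu etherification (PPh3, DIAD, THF, 0 °C) displaces the activated benzylic hydroxyl by the ortho phenol with inversion, and the route is rejoined at dihydroflavonol 15.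

2. Step 4. n-BuLi may deprotonate the benzylic CH2 of the benzyl ether (opening a [1,2]-Wittig rearrangement) instead of the ring, ring metalation may be incomplete, or the aryllithium may be quenched by proton transfer from the acetamide. The fallback generates the aryl anion by halogen–metal exchange instead of deprotonation. It sets out from 5. NBS in MeCN at 0 °C should brominate one of the two equivalent activated ring positions to give 1-(benzyloxy)-2-bromo-4-methoxy-3,5-bis(methoxymethoxy)benzene F3. Bromine–lithium exchange with n-BuLi in THF at −78 °C, much faster than any C–H deprotonation, then delivers aryllithium 7, where the route is rejoined (addition of 6 gives 9 as before).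

3. Step 9. Electrophilic iodination of ring A at C6, ortho to the free C7 phenol, may compete with dehydrogenation, and HI not buffered by acetate may attack the C5 benzyl ether. The fallback inverts the order of the last two operations and uses a halogen-free oxidation. It sets out from 15. Hydrogenolysis (H2, 10% Pd/C, EtOAc–MeOH) should give rac-(2S,3S)-3,5,7-trihydroxy-2-(3-hydroxy-4,5-dimethoxyphenyl)-8-methoxy-2,3-dihydro-4H-chromen-4-one F4. Dehydrogenation of this free flavanonol by air in hot aqueous NaHSO3, the classical halogen-free conversion of 5,7-dihydroxyflavanonols into flavonols, then rejoins the route at target 17.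

**Further compounds**

F1 | step 8 | rac-(2S,3R)-1-[6-(benzyloxy)-3-methoxy-2,4-bis(methoxymethoxy)phenyl]-3-[3-(benzyloxy)-4,5-dimethoxyphenyl]-2,3-dihydroxypropan-1-one | COCOc1cc(OCc2ccccc2)c(C(=O)[C@@H](O)[C@H](O)c2cc(OC)c(OC)c(OCc3ccccc3)c2)c(OCOC)c1OC
F2 | step 8 | rac-(2S,3R)-1-[6-(benzyloxy)-2,4-dihydroxy-3-methoxyphenyl]-3-[3-(benzyloxy)-4,5-dimethoxyphenyl]-2,3-dihydroxypropan-1-one | COc1c(O)cc(OCc2ccccc2)c(C(=O)[C@@H](O)[C@H](O)c2cc(OC)c(OC)c(OCc3ccccc3)c2)c1O
F3 | step 4 | 1-(benzyloxy)-2-bromo-4-methoxy-3,5-bis(methoxymethoxy)benzene | Brc1c(OCOC)c(OC)c(OCOC)cc1OCc1ccccc1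
F4 | step 9 | rac-(2S,3S)-3,5,7-trihydroxy-2-(3-hydroxy-4,5-dimethoxyphenyl)-8-methoxy-2,3-dihydro-4H-chromen-4-one | O=C1c2c(O)cc(O)c(OC)c2O[C@@H](c2cc(OC)c(OC)c(O)c2)[C@@H]1O
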